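Numbering (labdane): ring A = C1–C5 + C10 (C3–Br, C4 gem-dimethyl). Ring B = C5–C10. Ring C (oxocane) = O–C8–C9–C11–C12–C13–C14–C15, with the epoxide on C13–C14. Methyls: C16 on C13, C17 on C8, C18/C19 on C4, C20 on C10. TBS = tert-butyldimethylsilyl, TMS = trimethylsilyl.
Cuts in retrosynthetic order: epoxide O; C13=C14 (ring-closing metathesis) and O–C15 (allylation); C3–H/C5–H (one hydrogenation of a 3-bromo-2,5-diene); the two C4–CH3 bonds; ring A at C4=C5 and C1–C10 (Robinson annulation); C9–C11 (conjugate addition); C8–O back to C8–CHO; last, ring B at C6–C7 and C8–C9 ([4+2]).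
Enabling feature: in ring B the unsubstituted ethano bridge C6–C7 joins C5, a ring-fusion carbon that can begin as an enol-ether/ketone carbon, to the fully substituted, oxygenated C8 standing para to it. With C10 bearing a methyl group, this is the retron of a Diels–Alder reaction between the 2-silyloxy diene C6=C5(OSi)–C10(CH3)=C9 and methacrolein C7=C8(CH3)CHO, the formyl group being a latent C8–O.
Forward order of rings: B (step 2), A (step 7), C (step 16), oxirane (step 17).
Stereochemistry: C8 is the only centre set by a catalyst (chiral Lewis acid, step 2). C9 (anti to C8–O), C10 (anti to the C9 chain), C5 and C3 (together in one hydrogen-atom-transfer hydrogenation) and C13/C14 (peripheral attack on ring C) are relayed from it by substrate control.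

Key step: step 2

Assumption: the (R)-configured oxazaborolidinium catalyst is taken to expose the enal face that leads to (R)-4; should the sense be opposite, its equally available enantiomer is used and nothing else changes.

Step 1
Reactants: 1 3-methylbut-3-en-2-one
Product: 2 tert-butyl(dimethyl)[(3-methylbuta-1,3-dien-2-yl)oxy]silane
Conditions: TBSOTf, Et3N, Et2O, 0 °C
Reagents that add atoms: tert-butyldimethylsilyl trifluoromethanesulfonate (TBSOTf), CC(C)(C)[Si](C)(C)OS(=O)(=O)C(F)(F)F
Why: Soft enolisation at the only enolisable position (the acetyl CH3, the future C6) gives the 2-silyloxy diene by silyl enol ether formation, and no stereocenter is formed.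

Step 2
Reactants: 2 tert-butyl(dimethyl)[(3-methylbuta-1,3-dien-2-yl)oxy]silane; 3 methacrolein (2-methylprop-2-enal)
Product: 4 (1R)-4-(TBSO)-1,3-dimethylcyclohex-3-ene-1-carbaldehyde
Conditions: (R)-3,3-diphenyl-1-(o-tolyl)tetrahydropyrrolo[1,2-c][1,3,2]oxazaborole (20 mol %), HNTf2 (20 mol %), CH2Cl2, −78 °C
Reagents that add atoms: none
Why: The protonated oxazaborolidine binds the formyl oxygen of s-trans methacrolein and lowers its LUMO, and diene 2 adds in a concerted but asynchronous [4+2] cycloaddition in which the C6–C7 bond (diene CH2 next to C5–OSi to the enal β-CH2) runs ahead of the C8–C9 bond. The closest known reaction type is the chiral-Lewis-acid-catalysed enantioselective Diels–Alder reaction of α-substituted acroleins with 2,3-disubstituted and 2-silyloxy butadienes. Ring B is closed in the intermolecular [4+2] mode, both new σ bonds (C6–C7 and C8–C9) being made suprafacially on each partner. The only new stereocenter, quaternary C8, is controlled by the catalyst, whose formyl C–H···O contact holds the enal over one aryl group so that a single enal face stays open, and because neither diene terminus carries a substituent no endo/exo question arises. The step needs para regioselectivity (C5–O para to C8) and 1,4- rather than 1,2-attack on the enal: the silyloxy donor on C5 puts the largest HOMO coefficient on C6 and outweighs the C10 methyl, while the bulky TBS group and the low temperature disfavour the aldol-type pathway.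

Step 3
Reactants: 4 (1R)-4-(TBSO)-1,3-dimethylcyclohex-3-ene-1-carbaldehyde
Product: 5 (1R)-1,3-dimethyl-4-oxocyclohex-2-ene-1-carbaldehyde
Conditions: Pd(OAc)2 (1.05 equiv), MeCN, 25 °C
Reagents that add atoms: none
Why: Saegusa–Ito oxidation, in which the enolate of divalent palladium formed from the C5=C10 silyl enol ether loses a β-hydride from C9 to give the more substituted endocyclic enone, while quaternary C8 and the non-enolisable aldehyde are untouched.

Step 4
Reactants: 5 (1R)-1,3-dimethyl-4-oxocyclohex-2-ene-1-carbaldehyde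
Product: 7 (4R)-4-hydroxy-2,4-dimethylcyclohex-2-en-1-one, via formate 6 (not isolated)
Conditions: mCPBA, CH2Cl2, 0 to 25 °C; then K2CO3 (10 mol %), MeOH, 0 °C
Reagents that add atoms: 3-chloroperoxybenzoic acid (mCPBA), O=C(OO)c1cccc(Cl)c1
Why: Baeyer–Villiger oxidation of the α-quaternary aldehyde, in whose Criegee adduct the tertiary allylic C8 migrates in preference to hydrogen and with retention of configuration, the electron-poor enone is not epoxidised, and mild methanolysis of the formate frees the tertiary alcohol.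

Step 5
Reactants: 7 (4R)-4-hydroxy-2,4-dimethylcyclohex-2-en-1-one
Product: 8 (4R)-4-(TBSO)-2,4-dimethylcyclohex-2-en-1-one
Conditions: TBSOTf, 2,6-lutidine, CH2Cl2, 0 °C
Reagents that add atoms: tert-butyldimethylsilyl trifluoromethanesulfonate (TBSOTf), CC(C)(C)[Si](C)(C)OS(=O)(=O)C(F)(F)F
Why: Silylation of the tertiary alcohol with the reactive silyl triflate touches only the O–H bond and installs the bulky C8–OTBS group that steers step 6.

Step 6
Reactants: 8 (4R)-4-(TBSO)-2,4-dimethylcyclohex-2-en-1-one; 9 2-(2-bromoethyl)-2-methyl-1,3-dioxolane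
Product: 11 (3R,4R)-4-(TBSO)-2,4-dimethyl-3-[2-(2-methyl-1,3-dioxolan-2-yl)ethyl]-1-(TMSO)cyclohex-1-ene, via Grignard reagent 10 (not isolated)
Conditions: 9, Mg, THF, 25 °C; then CuBr·SMe2 (10 mol %), HMPA, TMSCl, 8, THF, −78 °C
Reagents that add atoms: chlorotrimethylsilane (TMSCl), C[Si](C)(C)Cl
Why: Copper-catalysed, TMSCl-accelerated conjugate addition, in which attack at C9 comes anti to the pseudoaxial C8–OTBS bond (steric shielding plus σ*C–O stereoelectronic assistance) and so sets C9 with C11 trans to the C8 oxygen, while TMSCl traps the enolate regiospecifically as the C5=C10 silyl enol ether.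

Step 7
Reactants: 11 (3R,4R)-4-(TBSO)-2,4-dimethyl-3-[2-(2-methyl-1,3-dioxolan-2-yl)ethyl]-1-(TMSO)cyclohex-1-ene; 12 3-(trimethylsilyl)but-3-en-2-one
Product: 16 8α-(TBSO)-13,13-ethylenedioxy-14,15,18,19-tetranorlabd-4-en-3-one (8R,9R,10R), via lithium enolate 13 (not isolated), via silyl diketone 14 (not isolated), via diketone 15 (not isolated)
Conditions: MeLi, THF, 0 °C; 12, −78 °C; then KOH (0.2 equiv), MeOH, 65 °C
Reagents that add atoms: none
Why: Robinson annulation in its regiospecific α-silyl vinyl ketone form, where MeLi releases the tetrasubstituted enolate, Michael addition occurs axially and anti to the C9 side chain (held pseudoaxial by A1,2 strain with the C10 methyl) so that C1 ends trans and C20 cis to C11, and methanolic base then removes the silyl group and closes ring A by aldol condensation of C4 onto C5.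

Step 8
Reactants: 16 8α-(TBSO)-13,13-ethylenedioxy-14,15,18,19-tetranorlabd-4-en-3-one (8R,9R,10R)
Product: 17 8α-(TBSO)-13,13-ethylenedioxy-14,15-dinorlabd-5-en-3-one (8R,9R,10R)
Conditions: KOt-Bu, MeI, t-BuOH–THF, 25 °C
Reagents that add atoms: iodomethane (MeI), CI
Why: Deconjugative double α-alkylation of the extended enolate of the enone, the standard entry to 4,4-dimethyl-5-en-3-ones, builds quaternary C4 and moves the alkene to C5=C6 without creating a stereocenter.

Step 9
Reactants: 17 8α-(TBSO)-13,13-ethylenedioxy-14,15-dinorlabd-5-en-3-one (8R,9R,10R)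
Product: 18 8α-(TBSO)-13,13-ethylenedioxy-14,15-dinorlabda-2,5-dien-3-yl trifluoromethanesulfonate (8R,9R,10R)
Conditions: KHMDS, PhNTf2, THF, −78 to 0 °C
Reagents that add atoms: N-phenylbis(trifluoromethanesulfonimide) (PhNTf2), O=S(=O)(N(c1ccccc1)S(=O)(=O)C(F)(F)F)C(F)(F)F
Why: Enol triflate formation, regiochemically unambiguous because C4 is quaternary and only C2 can be deprotonated.

Step 10
Reactants: 18 8α-(TBSO)-13,13-ethylenedioxy-14,15-dinorlabda-2,5-dien-3-yl trifluoromethanesulfonate (8R,9R,10R)
Product: 19 3-bromo-8α-(TBSO)-13,13-ethylenedioxy-14,15-dinorlabda-2,5-diene (8R,9R,10R)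
Conditions: [Cp*Ru(MeCN)3]OTf (5 mol %), LiBr, 1,3-dimethylimidazolidin-2-one, 60 °C
Reagents that add atoms: lithium bromide, [Li+].[Br-]
Why: Ruthenium-catalysed triflate-to-halide exchange of a cyclic alkenyl triflate, a known neutral route to alkenyl bromides that leaves the silyl ether, the ketal and the C5=C6 alkene untouched and forms no stereocenter.

Step 11
Reactants: 19 3-bromo-8α-(TBSO)-13,13-ethylenedioxy-14,15-dinorlabda-2,5-diene (8R,9R,10R)
Product: 20 3β-bromo-8α-(TBSO)-13,13-ethylenedioxy-14,15-dinorlabdane (3S,5R,8R,9R,10S)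
Conditions: Mn(dpm)3 (20 mol %), PhSiH3, t-BuOOH, i-PrOH, 25 °C
Reagents that add atoms: none
Why: Metal-hydride hydrogen-atom-transfer hydrogenation, known both for hindered alkenes and for alkenyl halides with retention of the halogen, adds H to C6 and C2 to give the tertiary C5 radical and the α-bromo C3 radical, and each takes its second hydrogen from the α face opposite the axial C19 and C20 methyls, giving the trans-decalin (5α-H) and the equatorial 3β-bromide, which are also the thermodynamic configurations.

Step 12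
Reactants: 20 3β-bromo-8α-(TBSO)-13,13-ethylenedioxy-14,15-dinorlabdane (3S,5R,8R,9R,10S)
Product: 21 3β-bromo-13,13-ethylenedioxy-14,15-dinorlabdan-8α-ol (3S,5R,8R,9R,10S)
Conditions: Bu4NF, THF, 60 °C
Reagents that add atoms: none
Why: Fluoride-induced desilylation of the tertiary silyl ether, to which the ketal is inert and which the equatorial neopentyl C3–Br bond survives because it has neither an antiperiplanar hydrogen for E2 nor an open backside for SN2.

Step 13
Reactants: 21 3β-bromo-13,13-ethylenedioxy-14,15-dinorlabdan-8α-ol (3S,5R,8R,9R,10S); 22 allyl bromide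
Product: 23 8α-allyloxy-3β-bromo-13,13-ethylenedioxy-14,15-dinorlabdane (3S,5R,8R,9R,10S)
Conditions: KH, THF, 0 °C; 22, Bu4NI (cat.), 25 °C
Reagents that add atoms: none
Why: Williamson etherification, in which KH deprotonates the equatorial tertiary alcohol and the reactive allylic halide alkylates oxygen, so that C8 keeps its configuration because only the O–H bond reacts.

Step 14
Reactants: 23 8α-allyloxy-3β-bromo-13,13-ethylenedioxy-14,15-dinorlabdane (3S,5R,8R,9R,10S)
Product: 24 8α-allyloxy-3β-bromo-14,15-dinorlabdan-13-one (3S,5R,8R,9R,10S)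
Conditions: HCl (cat.), THF–H2O, 25 °C
Reagents that add atoms: water, O
Why: Acid-catalysed ketal hydrolysis, placed after the O-allylation so that no free C8–OH is present to add to the C13 ketone and form a cyclic hemiketal or enol ether.

Step 15
Reactants: 24 8α-allyloxy-3β-bromo-14,15-dinorlabdan-13-one (3S,5R,8R,9R,10S)
Product: 25 8α-allyloxy-3β-bromo-15-norlabd-13-ene (3S,5R,8R,9R,10S)
Conditions: Ph3PCH3Br, KOt-Bu, THF, 0 to 25 °C
Reagents that add atoms: methyltriphenylphosphonium bromide, C[P+](c1ccccc1)(c1ccccc1)c1ccccc1.[Br-]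
Why: Wittig methylenation of the unhindered methyl ketone by the non-stabilised ylide, which cannot reach the shielded C3 bromide, gives the 1,1-disubstituted alkene needed for ring closure.

Step 16
Reactants: 25 8α-allyloxy-3β-bromo-15-norlabd-13-ene (3S,5R,8R,9R,10S)
Product: 26 (13Z)-3β-bromo-8α,15-epoxylabd-13-ene (3S,5R,8R,9R,10S)
Conditions: second-generation Grubbs catalyst (10 mol %), toluene (1 mM), 80 °C
Reagents that add atoms: none
Why: Ring-closing metathesis that starts at the monosubstituted allyl ether and closes onto the 1,1-disubstituted alkene, helped by the gauche, diequatorial C8–O and C9–C11 bonds of the rigid decalin that hold both arms together, the eight-membered ring allowing only the Z alkene.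

Step 17
Reactants: 26 (13Z)-3β-bromo-8α,15-epoxylabd-13-ene (3S,5R,8R,9R,10S)
Product: 27 3β-bromo-8α,15:13β,14β-diepoxylabdane (3S,5R,8R,9R,10S,13R,14S)
Conditions: dimethyldioxirane, acetone–CH2Cl2, −20 °C
Reagents that add atoms: dimethyldioxirane (DMDO), CC1(C)OO1
Why: Concerted syn epoxidation of the only alkene under neutral conditions, where staggering about C9–C11 and C8–O away from the axial C17 and C20 methyls should leave a boat-chair ring C in which C13=C14 hangs below the mean plane with its inner face covered by C11 and H9, so that attack on the open outer face should give the 13R,14S oxirane.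

Compound list
1 | 3-methylbut-3-en-2-one | CC(=O)C(C)=C | starting material
2 | tert-butyl(dimethyl)[(3-methylbuta-1,3-dien-2-yl)oxy]silane | C=C(C)C(=C)O[Si](C)(C)C(C)(C)C | intermediate
3 | methacrolein (2-methylprop-2-enal) | C=C(C)C=O | starting material
4 | (1R)-4-(TBSO)-1,3-dimethylcyclohex-3-ene-1-carbaldehyde | CC1=C(O[Si](C)(C)C(C)(C)C)CC[C@@](C)(C=O)C1 | intermediate
5 | (1R)-1,3-dimethyl-4-oxocyclohex-2-ene-1-carbaldehyde | CC1=C[C@](C)(C=O)CCC1=O | intermediate
6 | (1R)-1,3-dimethyl-4-oxocyclohex-2-en-1-yl formate | CC1=C[C@](C)(OC=O)CCC1=O | intermediate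
7 | (4R)-4-hydroxy-2,4-dimethylcyclohex-2-en-1-one | CC1=C[C@](C)(O)CCC1=O | intermediate
8 | (4R)-4-(TBSO)-2,4-dimethylcyclohex-2-en-1-one | CC1=C[C@](C)(O[Si](C)(C)C(C)(C)C)CCC1=O | intermediate
9 | 2-(2-bromoethyl)-2-methyl-1,3-dioxolane | CC1(CCBr)OCCO1 | starting material
10 | [2-(2-methyl-1,3-dioxolan-2-yl)ethyl]magnesium bromide | CC1(CC[Mg]Br)OCCO1 | intermediate
11 | (3R,4R)-4-(TBSO)-2,4-dimethyl-3-[2-(2-methyl-1,3-dioxolan-2-yl)ethyl]-1-(TMSO)cyclohex-1-ene | CC1=C(O[Si](C)(C)C)CC[C@@](C)(O[Si](C)(C)C(C)(C)C)[C@@H]1CCC2(C)OCCO2 | intermediate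
12 | 3-(trimethylsilyl)but-3-en-2-one | CC(=O)C(=C)[Si](C)(C)C | starting material
13 | lithium (3R,4R)-4-(TBSO)-2,4-dimethyl-3-[2-(2-methyl-1,3-dioxolan-2-yl)ethyl]cyclohex-1-en-1-olate | [Li+].CC1=C([O-])CC[C@@](C)(O[Si](C)(C)C(C)(C)C)[C@@H]1CCC2(C)OCCO2 | intermediate
14 | (2R,3R,4R)-4-(TBSO)-2,4-dimethyl-3-[2-(2-methyl-1,3-dioxolan-2-yl)ethyl]-2-[3-oxo-2-(trimethylsilyl)butyl]cyclohexan-1-one (silyl-bearing carbon undefined) | C[C@@]1(CC([Si](C)(C)C)C(C)=O)[C@@H](CCC2(C)OCCO2)[C@](C)(O[Si](C)(C)C(C)(C)C)CCC1=O | intermediate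
15 | (2R,3R,4R)-4-(TBSO)-2,4-dimethyl-3-[2-(2-methyl-1,3-dioxolan-2-yl)ethyl]-2-(3-oxobutyl)cyclohexan-1-one | C[C@@]1(CCC(C)=O)[C@@H](CCC2(C)OCCO2)[C@](C)(O[Si](C)(C)C(C)(C)C)CCC1=O | intermediate
16 | 8α-(TBSO)-13,13-ethylenedioxy-14,15,18,19-tetranorlabd-4-en-3-one (8R,9R,10R) | O=C1CC[C@]2(C)[C@@H](CCC3(C)OCCO3)[C@](C)(O[Si](C)(C)C(C)(C)C)CCC2=C1 | intermediate
17 | 8α-(TBSO)-13,13-ethylenedioxy-14,15-dinorlabd-5-en-3-one (8R,9R,10R) | CC1(C)C(=O)CC[C@]2(C)[C@@H](CCC3(C)OCCO3)[C@](C)(O[Si](C)(C)C(C)(C)C)CC=C12 | intermediate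
18 | 8α-(TBSO)-13,13-ethylenedioxy-14,15-dinorlabda-2,5-dien-3-yl trifluoromethanesulfonate (8R,9R,10R) | CC1(C)C(OS(=O)(=O)C(F)(F)F)=CC[C@]2(C)[C@@H](CCC3(C)OCCO3)[C@](C)(O[Si](C)(C)C(C)(C)C)CC=C12 | intermediate
19 | 3-bromo-8α-(TBSO)-13,13-ethylenedioxy-14,15-dinorlabda-2,5-diene (8R,9R,10R) | CC1(C)C(Br)=CC[C@]2(C)[C@@H](CCC3(C)OCCO3)[C@](C)(O[Si](C)(C)C(C)(C)C)CC=C12 | intermediate
20 | 3β-bromo-8α-(TBSO)-13,13-ethylenedioxy-14,15-dinorlabdane (3S,5R,8R,9R,10S) | CC1(C)[C@@H](Br)CC[C@]2(C)[C@@H](CCC3(C)OCCO3)[C@](C)(O[Si](C)(C)C(C)(C)C)CC[C@@H]12 | intermediate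
21 | 3β-bromo-13,13-ethylenedioxy-14,15-dinorlabdan-8α-ol (3S,5R,8R,9R,10S) | CC1(C)[C@@H](Br)CC[C@]2(C)[C@@H](CCC3(C)OCCO3)[C@](C)(O)CC[C@@H]12 | intermediate
22 | allyl bromide | C=CCBr | starting material
23 | 8α-allyloxy-3β-bromo-13,13-ethylenedioxy-14,15-dinorlabdane (3S,5R,8R,9R,10S) | CC1(C)[C@@H](Br)CC[C@]2(C)[C@@H](CCC3(C)OCCO3)[C@](C)(OCC=C)CC[C@@H]12 | intermediate
24 | 8α-allyloxy-3β-bromo-14,15-dinorlabdan-13-one (3S,5R,8R,9R,10S) | CC1(C)[C@@H](Br)CC[C@]2(C)[C@@H](CCC(C)=O)[C@](C)(OCC=C)CC[C@@H]12 | intermediate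
25 | 8α-allyloxy-3β-bromo-15-norlabd-13-ene (3S,5R,8R,9R,10S) | CC1(C)[C@@H](Br)CC[C@]2(C)[C@@H](CCC(C)=C)[C@](C)(OCC=C)CC[C@@H]12 | intermediate
26 | (13Z)-3β-bromo-8α,15-epoxylabd-13-ene (3S,5R,8R,9R,10S) | CC1(C)[C@@H](Br)CC[C@]2(C)[C@H]3CC/C(C)=C\CO[C@]3(C)CC[C@@H]12 | intermediate
27 | 3β-bromo-8α,15:13β,14β-diepoxylabdane (3S,5R,8R,9R,10S,13R,14S) | CC1(C)[C@@H](Br)CC[C@]2(C)[C@H]3CC[C@@]4(C)O[C@H]4CO[C@]3(C)CC[C@@H]12 | target

Total step count: 17. Longest linear sequence: 17 steps (from 1 to 27). Compounds 3, 9, 12 and 22 enter as purchased materials.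

Steps most likely to fail

Risk 1 (step 17). Ring C may react through a different conformer than the one argued, so the oxidant may prefer the other alkene face. The fallback sets out from 26 and reverses the facial outcome instead of tuning the oxidant. N-bromosuccinimide in THF–H2O places the bromonium ion on the face the oxidant prefers. Water then opens it anti at the tertiary C13 to give the 14α-bromo-13β-hydroxy bromohydrin F1. K2CO3 in MeOH closes the oxirane by internal SN2 displacement at C14, which puts the oxygen on the opposite face. The route is rejoined at 27.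

Risk 2 (step 11). Three things may go wrong. Hydrogen-atom transfer to the hindered C5=C6 alkene may be sluggish. Bromine may be lost by β-scission if hydrogen adds first to C3. The second hydrogen may reach C3 from the β face. The fallback sets out from 17 and sets the two centres separately by classical means.
- Heterogeneous hydrogenation (H2, Pd/C, EtOAc) delivers hydrogen to the α face and gives the trans-fused saturated 3-ketone F2.
- LiBH(s-Bu)3 attacks this ketone equatorially and gives the axial 3α-alcohol F3.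
- An Appel bromination (PPh3, CBr4, toluene) displaces the activated oxygen with inversion, and the route is rejoined at 20.

Risk 3 (step 7). Proton transfer between the hindered tetrasubstituted enolate and the enone or its adduct, together with enone polymerisation, may outrun formation of the quaternary C10 next to the branched C9. The fallback sets out from 11 and avoids any free enolate. A Mukaiyama–Michael addition of the neutral silyl enol ether to but-3-en-2-one under catalysis by TMSNTf2 (CH2Cl2, −78 °C), followed by aqueous work-up, gives diketone 15. This is isolated and cyclised in a separate step with KOH in MeOH, and the route is rejoined at 16 (new compounds: none F0).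

Further compounds
F1 | step 17 | (13R,14R)-3β,14α-dibromo-8α,15-epoxylabdan-13β-ol | CC1(C)[C@@H](Br)CC[C@]2(C)[C@H]3CC[C@@](C)(O)[C@H](Br)CO[C@]3(C)CC[C@@H]12
F2 | step 11 | 8α-(TBSO)-13,13-ethylenedioxy-14,15-dinorlabdan-3-one (5α-H, trans-fused) | CC1(C)C(=O)CC[C@]2(C)[C@@H](CCC3(C)OCCO3)[C@](C)(O[Si](C)(C)C(C)(C)C)CC[C@@H]12
F3 | step 11 | 8α-(TBSO)-13,13-ethylenedioxy-14,15-dinorlabdan-3α-ol (3R, axial OH) | CC1(C)[C@H](O)CC[C@]2(C)[C@@H](CCC3(C)OCCO3)[C@](C)(O[Si](C)(C)C(C)(C)C)CC[C@@H]12
F0 | step 7 | none | none
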